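**Strategy**

The cyclohexane (C1 = C(CH3)OH, C2 = CHBr, C4 = CH carrying the diene) is built from a prochiral cyclobutanone. In isopropenyl 3-oxocyclobutanecarboxylate the ester links the future C4 to the future C1 oxygen; zerovalent nickel with a chiral ligand inserts the isopropenyl C=C into one enantiotopic C(O)–CH2 bond, forming C1–C2 and C5–C6 in one operation. The step exploits the cis-1,4 relationship of the C1–O bond and the C4 substituent, enforced by the lactone bridge of the resulting 2-oxabicyclo[2.2.2]octanedione, and leaves C2 as a ketone for the bromide. The lactone carbon becomes the first dienyl carbon; a Heck reaction adds the linalool-derived bromotetrahydropyran.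

Key step: step 2

Remark: the sense of induction of the phosphoramidite in step 2 cannot be predicted; the ligand enantiomer that leads to (1R,4S)-3 is assumed to be chosen in a test run.

**Route**

Step 1
Reactants: 1 3-oxocyclobutane-1-carboxylic acid
Product: 2 prop-1-en-2-yl 3-oxocyclobutane-1-carboxylate
Conditions: propyne (excess), [RuCl2(p-cymene)]2 (1 mol %), P(2-furyl)3, Na2CO3 (cat.), toluene, 60 °C
Reagents that add atoms: propyne, CC#C
Why: Ruthenium-catalysed Markovnikov addition of a carboxylic acid to a terminal alkyne gives the isopropenyl (enol) ester and leaves the ketone alone.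

Step 2
Reactants: 2 prop-1-en-2-yl 3-oxocyclobutane-1-carboxylate
Product: 3 (1R,4S)-1-methyl-2-oxabicyclo[2.2.2]octane-3,6-dione
Conditions: Ni(cod)2 (10 mol %), BINOL-derived phosphoramidite with a bis(1-phenylethyl)amino group (20 mol %), toluene, 60 °C
Reagents that add atoms: none
Why: Proposed new method: zerovalent nickel should bind the ketone and the tethered isopropenyl C=C of the s-trans ester and undergo oxidative cyclization to an oxanickelacyclopentane, which forms C1–C2 of the target ring (ketone carbon to the internal alkene carbon) and closes the lactone ring in a 6-exo-trig mode; β-carbon elimination then cleaves one C(O)–CH2 bond of the strained cyclobutane and C(sp3)–C(sp3) reductive elimination from the seven-membered nickelacycle forms C5–C6 and closes the carbocycle. The closest known reaction type is the nickel-catalysed formal [4+2] insertion of alkynes, and of tethered 2-styryl alkenes with chiral phosphoramidites, into the C(O)–CH2 bond of cyclobutanones; new here are the ester tether and the enol ester as the two-carbon partner. Of the two new stereocentres, the bridgeheads C1 and C4, the relative configuration (C1–O cis to the C4 carbonyl carbon) is dictated by the two-atom lactone bridge and the absolute configuration by the ligand, which differentiates the enantiotopic alkene faces and with them the two enantiotopic C(O)–CH2 bonds. The step needs regioselectivity, secured by the short tether that lets the ketone carbon reach only the internal alkene carbon, and chemoselectivity over C(acyl)–O oxidative addition, β-acyloxy elimination and β-hydride elimination, which the π-acidic ligand, the anti disposition of the ester oxygen in the rigid nickelacycle and the bridgehead position of the only β-hydrogen should secure.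

Step 3
Reactants: 3 (1R,4S)-1-methyl-2-oxabicyclo[2.2.2]octane-3,6-dione
Product: 4 methyl (1S,4R)-4-hydroxy-4-methyl-3-oxocyclohexane-1-carboxylate
Conditions: NaOMe (0.1 equiv), MeOH, 0 °C
Reagents that add atoms: methanol, CO
Why: Transesterification of the strained bridged lactone frees the tertiary alcohol and the methyl ester without touching either stereocentre, the ester staying cis to the hydroxyl (its equatorial, thermodynamically preferred position).

Step 4
Reactants: 4 methyl (1S,4R)-4-hydroxy-4-methyl-3-oxocyclohexane-1-carboxylate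
Product: 5 methyl (1S,3R,4R)-3,4-dihydroxy-4-methylcyclohexane-1-carboxylate
Conditions: Me4NBH(OAc)3, MeCN/AcOH, −20 °C
Reagents that add atoms: none
Why: Evans–Saksena reduction: the borohydride binds the axial tertiary hydroxyl and delivers hydride to the same face of the neighbouring ketone, so the new C3 hydroxyl should be trans to the C4 hydroxyl (3R).

Step 5
Reactants: 5 methyl (1S,3R,4R)-3,4-dihydroxy-4-methylcyclohexane-1-carboxylate
Product: 7 methyl (3aR,5S,7aR)-7a-methyl-2,2-dioxohexahydro-1,3,2-benzodioxathiole-5-carboxylate (cyclic sulfate), via cyclic sulfite 6 (not isolated)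
Conditions: SOCl2, Et3N, CH2Cl2, 0 °C; then RuCl3 (1 mol %), NaIO4, MeCN/H2O, 0 °C
Reagents that add atoms: thionyl chloride, O=S(Cl)Cl; sodium periodate, [Na+].[O-]I(=O)(=O)=O
Why: Standard cyclic sulfate synthesis (cyclic sulfite, then ruthenium tetroxide oxidation); no C–O bond is broken, so both carbinol configurations are kept, the ring flipping to the chair with both oxygens equatorial.

Step 6
Reactants: 7 methyl (3aR,5S,7aR)-7a-methyl-2,2-dioxohexahydro-1,3,2-benzodioxathiole-5-carboxylate
Product: 9 methyl (1S,3S,4R)-3-bromo-4-hydroxy-4-methylcyclohexane-1-carboxylate, via lithium sulfate monoester 8 (not isolated)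
Conditions: LiBr, THF, 25 to 50 °C; then H2SO4 (cat.), H2O (2 equiv), THF, 25 °C
Reagents that add atoms: lithium bromide, [Li+].[Br-]
Why: SN2 opening of the cyclic sulfate by bromide at the secondary carbon with inversion sets C3 (S) with bromine cis to the tertiary oxygen, which is held as a sulfate monoester and cannot close an epoxide; acid hydrolysis of the monoester by S–O cleavage then frees the tertiary alcohol with retention.

Step 7
Reactants: 9 methyl (1S,3S,4R)-3-bromo-4-hydroxy-4-methylcyclohexane-1-carboxylate
Product: 11 (1R,2S,4S)-2-bromo-4-ethynyl-1-methylcyclohexan-1-ol, via hydroxy aldehyde 10 (not isolated)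
Conditions: i-Bu2AlH (2.2 equiv), CH2Cl2, −78 °C; MeOH; then K2CO3, dimethyl (1-diazo-2-oxopropyl)phosphonate, MeOH, 0 °C to rt
Reagents that add atoms: dimethyl (1-diazo-2-oxopropyl)phosphonate, COP(=O)(OC)C(=[N+]=[N-])C(C)=O
Why: Half-reduction of the ester (the aluminium hemiacetal is stable at −78 °C) and Seyferth–Gilbert homologation with the Ohira–Bestmann reagent in the same flask; the aldehyde α-centre can epimerize, but its equatorial configuration cis to the hydroxyl is both the one formed and the thermodynamically preferred one.

Step 8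
Reactants: 11 (1R,2S,4S)-2-bromo-4-ethynyl-1-methylcyclohexan-1-ol
Product: 13 (1R,2S,4S)-2-bromo-4-[(E)-1-iodoprop-1-en-2-yl]-1-methylcyclohexan-1-ol, via alkenylalane 12 (not isolated)
Conditions: AlMe3 (4 equiv), Cp2ZrCl2 (20 mol %), H2O (1 equiv), CH2Cl2, −20 °C; then I2, THF, −20 to 0 °C
Reagents that add atoms: trimethylaluminium, C[Al](C)C; iodine, II
Why: Negishi zirconium-catalysed carboalumination adds methyl and aluminium syn across the terminal alkyne with methyl on the internal carbon, and iodinolysis with retention gives the (E)-iodide; the hydroxyl is carried as its aluminium alkoxide, which in the cis bromohydrin cannot displace bromide.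

Step 9
Reactants: 14 (R)-linalool [(3R)-3,7-dimethylocta-1,6-dien-3-ol]
Product: 15 (3S,6R)-3-bromo-6-ethenyl-2,2,6-trimethyloxane
Conditions: 2,4,4,6-tetrabromocyclohexa-2,5-dien-1-one (TBCO), MeNO2, 0 °C to rt
Reagents that add atoms: TBCO, BrC1=CC(Br)(Br)C=C(Br)C1=O
Why: Bromonium-induced 6-endo (Markovnikov) cycloetherification by the tertiary alcohol through a chair transition state puts bromine equatorial; C6 (R) comes unchanged from linalool, and because methyl and vinyl are similar in size both C3 epimers are to be expected, the (3S,6R) isomer (bromine trans to vinyl) being separated by chromatography from its epimer and from 5-exo tetrahydrofurans.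

Step 10
Reactants: 13 (1R,2S,4S)-2-bromo-4-[(E)-1-iodoprop-1-en-2-yl]-1-methylcyclohexan-1-ol and 15 (3S,6R)-3-bromo-6-ethenyl-2,2,6-trimethyloxane
Product: 16 (1R,2S,4S)-2-bromo-4-[(2E,4E)-5-[(2R,5S)-5-bromo-2,6,6-trimethyloxan-2-yl]penta-2,4-dien-2-yl]-1-methylcyclohexan-1-ol
Conditions: Pd(OAc)2 (10 mol %), Bu4NCl, NaHCO3, DMF, 50 °C
Reagents that add atoms: none
Why: Heck reaction: oxidative addition of the alkenyl iodide with retention, insertion at the CH2 end of the vinyl group and β-hydride elimination, possible only toward the new bond because the neighbouring carbon is quaternary, should give the (E,E)-diene while the tertiary alcohol and both secondary bromides stay untouched.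

**Compound list**

1 | 3-oxocyclobutane-1-carboxylic acid | O=C1CC(C1)C(=O)O | starting material
2 | prop-1-en-2-yl 3-oxocyclobutane-1-carboxylate | CC(=C)OC(=O)C1CC(=O)C1 | intermediate
3 | (1R,4S)-1-methyl-2-oxabicyclo[2.2.2]octane-3,6-dione | O=C2[C@H]1CC[C@@](C)(O2)C(=O)C1 | intermediate
4 | methyl (1S,4R)-4-hydroxy-4-methyl-3-oxocyclohexane-1-carboxylate (OH cis to ester) | COC(=O)[C@H]1CC[C@@](C)(O)C(=O)C1 | intermediate
5 | methyl (1S,3R,4R)-3,4-dihydroxy-4-methylcyclohexane-1-carboxylate (trans diol) | COC(=O)[C@H]1CC[C@@](C)(O)[C@H](O)C1 | intermediate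
6 | cyclic sulfite of 5, methyl (3aR,5S,7aR)-7a-methyl-2-oxohexahydro-1,3,2-benzodioxathiole-5-carboxylate (both configurations at sulfur) | COC(=O)[C@H]1CC[C@@]2(C)OS(=O)O[C@@H]2C1 | intermediate (not isolated)
7 | methyl (3aR,5S,7aR)-7a-methyl-2,2-dioxohexahydro-1,3,2-benzodioxathiole-5-carboxylate | COC(=O)[C@H]1CC[C@@]2(C)OS(=O)(=O)O[C@@H]2C1 | intermediate
8 | lithium (1R,2S,4S)-2-bromo-4-(methoxycarbonyl)-1-methylcyclohexyl sulfate | [Li+].COC(=O)[C@H]1CC[C@@](C)(OS(=O)(=O)[O-])[C@@H](Br)C1 | intermediate (not isolated)
9 | methyl (1S,3S,4R)-3-bromo-4-hydroxy-4-methylcyclohexane-1-carboxylate (Br cis to OH) | COC(=O)[C@H]1CC[C@@](C)(O)[C@@H](Br)C1 | intermediate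
10 | (1S,3S,4R)-3-bromo-4-hydroxy-4-methylcyclohexane-1-carbaldehyde | O=C[C@H]1CC[C@@](C)(O)[C@@H](Br)C1 | intermediate (not isolated)
11 | (1R,2S,4S)-2-bromo-4-ethynyl-1-methylcyclohexan-1-ol | C#C[C@H]1CC[C@@](C)(O)[C@@H](Br)C1 | intermediate
12 | dimethylaluminium alkoxide of (1R,2S,4S)-2-bromo-4-[(E)-1-(dimethylalumanyl)prop-1-en-2-yl]-1-methylcyclohexan-1-ol | C/C(=C\[Al](C)C)[C@H]1CC[C@@](C)(O[Al](C)C)[C@@H](Br)C1 | intermediate (not isolated)
13 | (1R,2S,4S)-2-bromo-4-[(E)-1-iodoprop-1-en-2-yl]-1-methylcyclohexan-1-ol | C/C(=C\I)[C@H]1CC[C@@](C)(O)[C@@H](Br)C1 | intermediate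
14 | (R)-linalool, (3R)-3,7-dimethylocta-1,6-dien-3-ol | C=C[C@](C)(O)CCC=C(C)C | starting material
15 | (3S,6R)-3-bromo-6-ethenyl-2,2,6-trimethyloxane (Br trans to vinyl) | C=C[C@@]1(C)CC[C@H](Br)C(C)(C)O1 | intermediate
16 | (1R,2S,4S)-2-bromo-4-[(2E,4E)-5-[(2R,5S)-5-bromo-2,6,6-trimethyloxan-2-yl]penta-2,4-dien-2-yl]-1-methylcyclohexan-1-ol | C/C(=C\C=C\[C@@]1(C)CC[C@H](Br)C(C)(C)O1)[C@H]1CC[C@@](C)(O)[C@@H](Br)C1 | target

**Count and risks**

Total step count: 10. Longest linear sequence: 9 (steps 1 to 8 and step 10).

Steps most likely to fail: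

1. Step 2 (Proposed new method). What may go wrong: zerovalent nickel adds into the C(acyl)–O bond of the enol ester, or the nickelacycle undergoes β-acyloxy elimination instead of C–C reductive elimination; enantioface selection may also be poor. The fallback uses known chemistry and makes the same two ring bonds. It sets out from no numbered compound, because nothing before 3 contains the six-membered ring, but from bought dimethyl malonate and dimethyl 2-methylidenepentanedioate, and it comes back to the route at 9. NaOMe in MeOH should give by Michael addition tetramethyl pentane-1,1,3,5-tetracarboxylate F1, which in the same flask undergoes Dieckmann condensation to trimethyl 4-oxocyclohexane-1,3,5-tricarboxylate F2. Krapcho dealkoxycarbonylation (NaCl, wet DMSO, 150 °C) gives achiral methyl 4-oxocyclohexane-1-carboxylate F3. Enantioselective enamine-catalysed α-bromination (chiral 4,5-diphenylimidazolidine, 4,4-dibromo-2,6-di-tert-butylcyclohexa-2,5-dien-1-one) desymmetrizes the ketone and, after equilibration to the cis isomer, gives methyl (1S,3S)-3-bromo-4-oxocyclohexane-1-carboxylate F4. MeTi(OiPr)3 then adds methyl anti to bromine to give 9. This fallback gives up the stereochemical work of the key step: the ring is made achiral and the stereocentres rest on the bromination and on the face selectivity of the methyl addition.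

2. Step 6. What may go wrong: elimination or attack at the tertiary carbon during opening of the sulfate, and C–O heterolysis with elimination during hydrolysis of the tertiary sulfate monoester. The fallback sets out from 3 and comes back at 11, keeping the tertiary oxygen masked as the lactone. NaBH4 in MeOH at −20 °C, with hydride expected from the less hindered lactone face, gives (1R,4S,6R)-6-hydroxy-1-methyl-2-oxabicyclo[2.2.2]octan-3-one F5. Tf2O and pyridine give its trifluoromethanesulfonate F6, and Bu4NBr in toluene displaces it with inversion to (1R,4S,6S)-6-bromo-1-methyl-2-oxabicyclo[2.2.2]octan-3-one F7. i-Bu2AlH at −78 °C, then the Ohira–Bestmann reagent with K2CO3 in MeOH, converts the lactone through its lactol into alkyne 11.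

3. Step 10. What may go wrong: slow insertion into the hindered alkene, insertion with reversed regiochemistry, or isomerization of the diene by palladium hydride. The fallback sets out from 15 and 11 and comes back at 16. Ozonolysis of 15 (O3, CH2Cl2, −78 °C; Me2S) gives (2R,5S)-5-bromo-2,6,6-trimethyloxane-2-carbaldehyde F8. Takai iodoolefination (CrCl2, CHI3, THF) gives (2R,5S)-5-bromo-2-[(E)-2-iodoethenyl]-2,6,6-trimethyloxane F9. The alane 12, made from 11 as in the first half of step 8, is then coupled with F9 (ZnCl2, Pd(PPh3)4, THF; Negishi coupling) to give 16 with both double bonds formed stereospecifically.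

**Further compounds**

F1 | step 2 | tetramethyl pentane-1,1,3,5-tetracarboxylate | COC(=O)C(C(=O)OC)CC(C(=O)OC)CCC(=O)OC
F2 | step 2 | trimethyl 4-oxocyclohexane-1,3,5-tricarboxylate | COC(=O)C1CC(C(=O)OC)C(=O)C(C(=O)OC)C1
F3 | step 2 | methyl 4-oxocyclohexane-1-carboxylate | COC(=O)C1CCC(=O)CC1
F4 | step 2 | methyl (1S,3S)-3-bromo-4-oxocyclohexane-1-carboxylate | COC(=O)[C@H]1CCC(=O)[C@@H](Br)C1
F5 | step 6 | (1R,4S,6R)-6-hydroxy-1-methyl-2-oxabicyclo[2.2.2]octan-3-one | O=C2[C@H]1CC[C@@](C)(O2)[C@H](O)C1
F6 | step 6 | (1R,4S,6R)-1-methyl-3-oxo-2-oxabicyclo[2.2.2]octan-6-yl trifluoromethanesulfonate | O=C2[C@H]1CC[C@@](C)(O2)[C@H](OS(=O)(=O)C(F)(F)F)C1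
F7 | step 6 | (1R,4S,6S)-6-bromo-1-methyl-2-oxabicyclo[2.2.2]octan-3-one | O=C2[C@H]1CC[C@@](C)(O2)[C@@H](Br)C1
F8 | step 10 | (2R,5S)-5-bromo-2,6,6-trimethyloxane-2-carbaldehyde | O=C[C@@]1(C)CC[C@H](Br)C(C)(C)O1
F9 | step 10 | (2R,5S)-5-bromo-2-[(E)-2-iodoethenyl]-2,6,6-trimethyloxane | I/C=C/[C@@]1(C)CC[C@H](Br)C(C)(C)O1
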